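**Retrosynthetic overview**
1. 26 ⇒ 22 + 24. C12–C13 is made by B-alkyl Suzuki–Miyaura coupling, and the 13Z geometry arrives ready-made in 24. The 18-benzoate comes from benzaldehyde and C17 from methylenation of an 8-ketone.
2. Ring B (formed last) ⇒ ring enlargement of the trans-hydrindan-8-one 13. A thioallyl unit (C9, C11, C12) is added to C8, then C10 shifts from C8 to C9.
3. 13 ⇒ 10. 5α-H and 6α-OH come from an 18-OH-guided hydroboration of the 5-ene. C4 is set by α-face hydroxymethylation of a dienolate, and the C3 oxygen is then deleted.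
4. Ring A (formed first, onto the purchased five-membered ring) ⇒ amino-acid-catalysed annulation of 1 with 2, which sets C10.
5. Ring order: cyclopentane (bought) → ring A → ring B by five-to-six enlargement.

Assumption: labdane numbering is used for all compounds. In the hydrindanes 4–18, ring A is C1–C5/C10, the five-membered ring is C5, C6, C7, C8, C10, and C9 is still missing. α is the face opposite the C10 methyl (C20). Formaldehyde 6 is bought as paraformaldehyde and cracked.

**Step 1**
Reactants: 1 2-methylcyclopentane-1,3-dione; 2 pent-1-en-3-one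
Product: 4 (7aS)-4,7a-dimethyl-2,3,7,7a-tetrahydro-1H-indene-1,5(6H)-dione, via triketone 3 (not isolated)
Conditions: Et3N (5 mol %), DMF, 23 °C; then (S)-phenylalanine (1.0 equiv), (+)-camphor-10-sulfonic acid (0.5 equiv), 30 to 70 °C; one recrystallisation
Reagents that add atoms: none
Why: Michael addition followed by a Hajos–Parrish–Eder–Sauer–Wiechert enamine aldol condensation, in which the (S)-amino acid distinguishes the two enantiotopic ring carbonyls and sets C10 as S (about 90% ee, raised by recrystallisation).

**Step 2**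
Reactants: 4 enedione
Product: 5 8-ethylene ketal of 4
Conditions: TMSOCH2CH2OTMS (1.2 equiv), TMSOTf (5 mol %), CH2Cl2, −78 to −40 °C
Reagents that add atoms: 1,2-bis(trimethylsilyloxy)ethane, C[Si](C)(C)OCCO[Si](C)(C)C
Why: Noyori ketalisation under kinetic control takes the saturated C8 ketone and leaves the less electrophilic tetrasubstituted enone alone, and no stereocentre is touched.

**Step 3**
Reactants: 5 ketal enone; 6 formaldehyde
Product: 8 4α-(hydroxymethyl)-4β-methyl-5-en-3-one 8-ketal, via potassium dienolate 7 (not isolated)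
Conditions: KOt-Bu (1.1 equiv), THF, 0 °C; CH2O (monomer in THF, 3 equiv), −78 °C, 15 min; AcOH, −78 °C
Reagents that add atoms: potassium tert-butoxide, CC(C)(C)[O-].[K+] (potassium in 7 only)
Why: Deconjugative α-aldol hydroxymethylation of the thermodynamic extended enolate, in which CH2O attacks C4 from the α face (anti to the angular C20 methyl) to give 4α-CH2OH/4β-CH3 and move the alkene to C5=C6, while the cold acidic quench forestalls retro-aldol.

**Step 4**
Reactants: 8 hydroxymethyl ketone
Product: 10 18-hydroxy-5-ene 8-ketal (C3 now CH2), via tosylhydrazone 9 (not isolated)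
Conditions: TsNHNH2, MeOH, 50 °C; evaporate; catecholborane (3 equiv), CHCl3, −10 to 0 °C; NaOAc·3H2O, reflux
Reagents that add atoms: 4-methylbenzenesulfonohydrazide, Cc1ccc(cc1)S(=O)(=O)NN (in 9 only)
Why: Caglioti–Kabalka deoxygenation (hydride addition to the tosylhydrazone, then loss of sulfinate and N2) removes the only free ketone without strong base, so the β-hydroxy ketone cannot retro-aldolise, the unconjugated alkene stays put, and C4 and C10 are untouched.

**Step 5**
Reactants: 10 homoallylic alcohol
Product: 13 6α,18-dihydroxy-trans-hydrindan-8-one, via cyclic borinate 11 (not isolated), via diol ketal 12 (not isolated)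
Conditions: BH3·THF (3 equiv), THF, 0 to 40 °C; NaOH, H2O2, 0 to 23 °C; then 2 M HCl, THF, 23 °C
Reagents that add atoms: borane (as BH3·THF), B (boron in 11 only); hydrogen peroxide, OO (oxygen on C6); water, O (carbonyl oxygen on C8)
Why: Brown hydroboration–oxidation in which the 18-O–BH2 group delivers B–H to the α face (also the face free of C19 and C20), so syn addition puts H on C5α and boron, then OH with retention, on C6α to give the trans fusion, and mild acid finally frees the C8 ketone.

**Step 6**
Reactants: 13 keto diol; 14 allyl methyl sulfide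
Product: 17 8β-hydroxy-8α-[1-(methylthio)allyl] triol (C9 epimers), via lithiated sulfide 15 (not isolated), via titanium ate complex 16 (not isolated)
Conditions: 14 (3.5 equiv), s-BuLi, THF, −78 °C; Ti(OiPr)4, −78 °C; then 13, −78 to −30 °C; H2O work-up
Reagents that add atoms: sec-butyllithium, [Li]C(C)CC (lithium in 15 and 16 only); titanium tetraisopropoxide, CC(C)O[Ti](OC(C)C)(OC(C)C)OC(C)C (in 16 only)
Why: Carbonyl addition of a heteroatom-substituted allyl titanium ate complex, which reacts at the sulfur-bearing carbon, is too weakly basic to enolise or retro-aldolise the β-hydroxy ketone (two equivalents only cap the hydroxyls), and attacks C8 from the α face anti to C20, the C9 configuration being irrelevant at this stage.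

**Step 7 (key step)**
Reactants: 17 β-hydroxy allylic sulfide
Product: 19 6α,18-dihydroxy-13,14,15,16,17-pentanorlabd-11-en-8-one, via sulfonium triflate 18 (not isolated)
Conditions: MeOTf (1.05 equiv), 2,6-di-tert-butyl-4-methylpyridine (1.5 equiv), CH2Cl2, −78 to 0 °C; then (CF3)2CHOH, 0 to 40 °C; used crude
Reagents that add atoms: methyl trifluoromethanesulfonate, COS(=O)(=O)C(F)(F)F (methyl and triflate in 18 only)
Why: Proposed new method: chemoselective S-methylation makes an allylic dimethylsulfonium nucleofuge that can ionise only at C9 (the C8 oxygen stays a free hydroxyl, so no C8 cation forms and, without a real base, oxirane closure is slow); in the ionising, non-nucleophilic fluoroalcohol the developing allyl cation is intercepted by a 1,2-shift of the electron-rich quaternary C10 (C7 is deactivated by the C6 oxygen) with retention at C10, the carbinol collapses to the C8 ketone and the strained trans-hydrindane becomes the trans-decalin, the vinyl group taking the equatorial 9β position in the chair-like transition state (also its thermodynamic, epimerisable position); the closest known reaction types are semipinacol ring enlargements of halohydrin magnesium salts and 1,2-diol monosulfonates and the palladium-catalysed Wagner–Meerwein shift of vinylcyclobutanols, none shown for an allylic sulfonium group on an unstrained cyclopentanol.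

**Step 8**
Reactants: 19 α-vinyl ketone
Product: 20 13,14,15,16-tetranorlabda-8(17),11-diene-6α,18-diol
Conditions: Zn, CH2Br2, TiCl4 (pre-aged reagent, excess), THF–CH2Cl2, 0 to 23 °C
Reagents that add atoms: dibromomethane, BrCBr
Why: Takai–Lombardo methylenation, whose non-basic gem-dimetallic reagent converts hindered enolisable ketones without epimerising C9, conjugating the vinyl group or eliminating the β-hydroxyl, and which tolerates free alcohols.

**Step 9**
Reactants: 20 diene diol; 21 benzaldehyde
Product: 22 18-benzoate of 20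
Conditions: 21 (1.5 equiv), 1,4-dimethyl-1,2,4-triazolium iodide (10 mol %), DBU (1.1 equiv), 3,3′,5,5′-tetra-tert-butyldiphenoquinone (1.5 equiv), THF, 23 °C
Reagents that add atoms: none
Why: N-heterocyclic-carbene-catalysed oxidative esterification, in which the mild acyl azolium made from benzaldehyde acylates only the primary 18-OH and leaves the hindered secondary 6α-OH and both alkenes untouched.

**Step 10**
Reactants: 23 but-2-ynoic acid
Product: 24 (Z)-3-iodobut-2-enoic acid
Conditions: NaI (1.6 equiv), AcOH, 110 °C
Reagents that add atoms: sodium iodide, [Na+].[I-]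
Why: Conjugate hydroiodination of an ynoic acid, in which anti addition of H and I places iodine cis to the carboxyl group (Z).

**Step 11**
Reactants: 22 diene benzoate; 24 (Z)-3-iodobut-2-enoic acid
Product: 26 6α-hydroxy-18-benzoyloxylabda-8(17),13Z-dien-15-oic acid (CNP0304840.1), via trialkylborane 25 (not isolated)
Conditions: Sia2BH (2.3 equiv, from BH3·THF and 2-methylbut-2-ene), THF, 0 °C; then 24, PdCl2(dppf) (5 mol %), AsPh3, Cs2CO3, DMF–H2O, 23 °C; citric acid work-up
Reagents that add atoms: bis(1,2-dimethylpropyl)borane, CC(C)C(C)BC(C)C(C)C (boron in 25 only)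
Why: Disiamylborane hydroborates the monosubstituted vinyl group far faster than the hindered 1,1-disubstituted C8=C17, and the B-alkyl Suzuki–Miyaura coupling transfers the primary alkyl group with retention of the iodoalkene geometry, so 13Z is carried over from 24 while benzoate, 6-OH and the free acid survive the mild carbonate base.

**Compound list**
1 | 2-methylcyclopentane-1,3-dione | CC1C(=O)CCC1=O | starting material
2 | pent-1-en-3-one (ethyl vinyl ketone) | C=CC(=O)CC | starting material
3 | 2-methyl-2-(3-oxopentyl)cyclopentane-1,3-dione | CCC(=O)CCC1(C)C(=O)CCC1=O | intermediate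
4 | (7aS)-4,7a-dimethyl-2,3,7,7a-tetrahydro-1H-indene-1,5(6H)-dione (4-en-3-one, 8-one, 10β-CH3) | O=C1CCC2=C(C)C(=O)CC[C@@]21C | intermediate
5 | 8-ethylene ketal of 4 | C1COC2(O1)CCC3=C(C)C(=O)CC[C@@]32C | intermediate
6 | formaldehyde | C=O | starting material
7 | potassium 3,5-dienolate of 5 | C1COC2(O1)CC=C3C(C)=C([O-])CC[C@@]32C.[K+] | intermediate
8 | 4α-(hydroxymethyl)-4β-methyl-5-en-3-one 8-ketal | C1COC2(O1)CC=C3[C@](C)(CO)C(=O)CC[C@@]32C | intermediate
9 | 3-tosylhydrazone of 8 | C1COC2(O1)CC=C3[C@](C)(CO)C(=NNS(=O)(=O)c4ccc(C)cc4)CC[C@@]32C | intermediate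
10 | 18-hydroxy-5-ene 8-ketal (3-deoxy) | C1COC2(O1)CC=C3[C@](C)(CO)CCC[C@@]32C | intermediate
11 | cyclic borinate (B on C6α and O18, 5α-H) | C1COC2(O1)C[C@H]4[C@H]3[C@](C)(COB4)CCC[C@@]32C | intermediate
12 | 6α,18-diol 8-ketal (trans-hydrindane) | C1COC2(O1)C[C@H](O)[C@H]3[C@](C)(CO)CCC[C@@]32C | intermediate
13 | 6α,18-dihydroxy-trans-hydrindan-8-one | O=C1C[C@H](O)[C@H]2[C@](C)(CO)CCC[C@@]21C | intermediate
14 | allyl methyl sulfide | C=CCSC | starting material
15 | [1-(methylthio)allyl]lithium | [Li]C(SC)C=C | intermediate
16 | Li[Ti(OiPr)4(CH(SMe)CH=CH2)] | [Li+].C=CC(SC)[Ti-](OC(C)C)(OC(C)C)(OC(C)C)OC(C)C | intermediate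
17 | 8β-hydroxy-8α-[1-(methylthio)allyl]-6α,18-diol (C9 epimers) | O[C@@]1(C(SC)C=C)C[C@H](O)[C@H]2[C@](C)(CO)CCC[C@@]21C | intermediate
18 | dimethylsulfonium triflate of 17 | O[C@@]1(C(C=C)[S+](C)C)C[C@H](O)[C@H]2[C@](C)(CO)CCC[C@@]21C.[O-]S(=O)(=O)C(F)(F)F | intermediate
19 | 6α,18-dihydroxy-13,14,15,16,17-pentanorlabd-11-en-8-one (9β-vinyl, 9α-H) | O=C1C[C@H](O)[C@H]2[C@](C)(CO)CCC[C@]2(C)[C@H]1C=C | intermediate
20 | 13,14,15,16-tetranorlabda-8(17),11-diene-6α,18-diol | C=C1C[C@H](O)[C@H]2[C@](C)(CO)CCC[C@]2(C)[C@H]1C=C | intermediate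
21 | benzaldehyde | O=Cc1ccccc1 | starting material
22 | 18-benzoate of 20 | C=C1C[C@H](O)[C@H]2[C@](C)(COC(=O)c3ccccc3)CCC[C@]2(C)[C@H]1C=C | intermediate
23 | but-2-ynoic acid | CC#CC(=O)O | starting material
24 | (Z)-3-iodobut-2-enoic acid | C/C(I)=C/C(=O)O | intermediate
25 | 12-(disiamylboryl) 6-O-(disiamylboryl) derivative of 22 | C=C1C[C@H](OB(C(C)C(C)C)C(C)C(C)C)[C@H]2[C@](C)(COC(=O)c3ccccc3)CCC[C@]2(C)[C@H]1CCB(C(C)C(C)C)C(C)C(C)C | intermediate
26 | 6α-hydroxy-18-benzoyloxylabda-8(17),13Z-dien-15-oic acid | C=C1C[C@H](O)[C@H]2[C@](C)(COC(=O)c3ccccc3)CCC[C@]2(C)[C@H]1CC/C(C)=C\C(=O)O | target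

**Totals:** 11 steps in all. The longest linear sequence is 10 steps (steps 1–9 and 11); step 10 is the side branch.

**Three steps most likely to fail**

Step 7 (the new ring enlargement). Ionisation may be too slow, or oxirane closure, a C7 shift or capture of the allyl cation may win.

Step 3 (reversible aldol at a carbon that becomes quaternary). Retro-aldol, attack at C6 or double addition are the risks. The fallback sets out from 5 and replaces the reversible aldol by an irreversible alkylation followed by C–B oxidation. The same dienolate 7 is alkylated with 2-(iodomethyl)-4,4,5,5-tetramethyl-1,3,2-dioxaborolane, again from the α face, to give the 4α-(pinacolborylmethyl) ketone F1. NaBO3·4H2O in THF–H2O converts C–B into C–OH, and the sequence comes back at 8.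

Step 11 (vinyl against C8=C17 selectivity, and transfer from a disiamylborane). The fallback sets out from 22 and separates hydroboration from coupling. Catalysed hydroboration with pinacolborane ([Ir(cod)Cl]2, dppe), which leaves 1,1-disubstituted alkenes alone, gives the 12-pinacolboronate F2. NaBO3·4H2O gives the primary alcohol F3, and I2, PPh3 and imidazole give the primary iodide F4. Zinc dust with LiCl gives the alkylzinc iodide F5. A Negishi coupling (PdCl2(dppf)) with the sodium salt of 24, which retains the alkene geometry, comes back at 26.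

**Further compounds**
F1 | step 3 | 4α-[(pinacolboryl)methyl]-4β-methyl-5-en-3-one 8-ketal | C1COC2(O1)CC=C3[C@](C)(CB4OC(C)(C)C(C)(C)O4)C(=O)CC[C@@]32C
F2 | step 11 | 12-pinacolboronate from 22 | C=C1C[C@H](O)[C@H]2[C@](C)(COC(=O)c3ccccc3)CCC[C@]2(C)[C@H]1CCB4OC(C)(C)C(C)(C)O4
F3 | step 11 | 12-alcohol | C=C1C[C@H](O)[C@H]2[C@](C)(COC(=O)c3ccccc3)CCC[C@]2(C)[C@H]1CCO
F4 | step 11 | 12-iodide | C=C1C[C@H](O)[C@H]2[C@](C)(COC(=O)c3ccccc3)CCC[C@]2(C)[C@H]1CCI
F5 | step 11 | 12-(iodozincio) compound | C=C1C[C@H](O)[C@H]2[C@](C)(COC(=O)c3ccccc3)CCC[C@]2(C)[C@H]1CC[Zn]I
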